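The runs stem from a simulated flask with made-up constants.

- Start from Monday's run. At 0.56 mol% precatalyst it read an excess of left-handed product of 59.6 % at 6.00 min. Wednesday's run, at 1.2 mol%, read less at the same time: 44.4 %.

| flask | left-handed substrate | right-handed substrate | partner | precatalyst | remark | time |
|---|---|---|---|---|---|---|
| Monday's | 0.73 M | 0.73 M | 3 equiv | 0.56 mol% | run made earlier |  |
| Friday's | 0.73 M | 0.73 M | 3 equiv | 0.85 mol% | run made earlier |  |
| Wednesday's | 0.73 M | 0.73 M | 3 equiv | 1.2 mol% | run made earlier |  |
| alder | 0.73 M | 0.73 M | 3.00 equiv | 1.4 mol% |  | 8.0 min |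
| cedar | 0.73 M | 0.73 M | 3.00 equiv | 0.5 mol% |  | 8.0 min |

| run | time / min | left-handed product / % | right-handed product / % |
|---|---|---|---|
| Monday's | 0.417 | 1.6 | 0 |
| Monday's | 1.00 | 2.8 | 1.5 |
| Monday's | 2.50 | 11.2 | 4.2 |
| Monday's | 6.00 | 25.7 | 6.5 |
| Friday's | 1.33 | 6.1 | 1.3 |
| Friday's | 3.00 | 19.9 | 4.9 |
| Friday's | 4.00 | 23.2 | 7.5 |
| Friday's | 6.00 | 32.0 | 9.0 |
| Wednesday's | 0.417 | 0 | 0 |
| Wednesday's | 1.00 | 6.1 | 3.4 |
| Wednesday's | 2.50 | 20.1 | 6.9 |
| Wednesday's | 6.00 | 38.7 | 14.9 |

(standard deviation of a reading: 1 percentage point)

- free catalyst is single-handed; left-handed substrate and right-handed substrate are mirror images of each other, charged as a racemate, each of them at the stated concentration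
- an excess is below zero if the other one leads

1. which one finishes higher in excess of left-handed product over right-handed product in the product ("neither" within 2 percentage points) (alder / cedar / neither)
2. excess of left-handed product over right-handed product in the product at the end, alder
3. excess of left-handed product over right-handed product in the product at the end, cedar

- Freeze what stays nearly constant. For each substrate, take the part of its own charge still unconverted, which is one minus twice its product reading. Take the logarithm of each part and divide left-handed by right-handed.
- Pooled over the last readings of the earlier runs, this ratio reads 4.67. Call it the selectivity factor s. Singly, Monday's run reads 5.18 and Wednesday's 4.20, with readings that scatter by 1 percentage point.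
- Call minus the left-handed logarithm the reach. From Monday's run to Wednesday's, the reach grew 2.06 times, and the loading 2.14 times. So I scale the pooled reach with loading and, as my own assumption, with time.
- Cedar looks like Monday's run, but its loading times time is 1.19 times Monday's. Its reach comes to 0.825.
- Alder has the same time at a higher loading than cedar, so its reach is 2.31.
- Divide each reach by s to get the right-handed one. I then get 39.6 % for alder and 55.3 % for cedar. In this reckoning alder ends lower than cedar because its reach is longer.
- The forecast names cedar, with 40 % for alder and 56 % for cedar. “The excess should be higher in cedar, because it stops at lower conversion.” My cedar figure stands below the forecast's.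
- The flask gives cedar, with 38.7 % for alder and 53.9 % for cedar. At 8.00 min alder holds 45.8 % left-handed and 20.3 % right-handed product, cedar 27.6 % and 8.28 %. Alder's products at that time give s as 4.76, against 4.67 read from the earlier runs.

    free catalyst + left-handed substrate ⇌ catalyst intermediate A (K = 2.89 M⁻¹, k = 1100 M⁻¹ min⁻¹)
    free catalyst + right-handed substrate ⇌ catalyst intermediate B (K = 1.70 M⁻¹, k = 1780 M⁻¹ min⁻¹)
    partner + catalyst intermediate A → free catalyst + left-handed product (k = 26.2 M⁻¹ min⁻¹)
    partner + catalyst intermediate B → free catalyst + right-handed product (k = 9.30 M⁻¹ min⁻¹)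
    left-handed substrate ⇌ right-handed substrate (k = 0.00847 min⁻¹)
    partner ⇌ dormant form (K = 3.10, k = 0.0467 min⁻¹)
    precatalyst → free catalyst (k = 1.15 min⁻¹)

- Now take cedar left until 20 min, with 42.2 % left-handed product. There s gives an excess of 44.0 %. The computed result is 46.0 %.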